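**Direct plan and its weak points**

A direct plan would make ring B first: vanillin A1 would be taken in five steps (MOM ether, Dakin oxidation, benzylation, bromination, lithiation/CO2) to the benzoic acid A2.
Its chloride would C-acylate the lithium enolate of the sulfinyl enaminone A3, acid would close the 5-sulfinyl-4-pyranone, and acetylation would give A4.
Ring A would come last: a thermal Diels–Alder reaction of A4 with the bis(silyloxy)diene A5, sulfenic acid loss and aromatisation to the 2'-O-benzyl flavone A6, then hydrogenolysis.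
Weak point 1: the ring A Diels–Alder/elimination/aromatisation on a monocyclic 4-pyranone would have no precedent, would ask an aromatic-like dienophile to react without Lewis acid, and would stake the whole phloroglucinol ring on the last C–C bond-forming step.
Weak point 2: the five steps from A1 to A2 would be protecting-group and redox traffic that forms one C–C bond.
Weak point 3: the enolate C-acylation and acid closure to the pyranone would need two equivalents of A3, would compete with O-acylation, and would carry a sulfinyl group that serves only as a leaving group.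

**Retrosynthetic overview of the new route**

The 5'-acetate is read as the Baeyer–Villiger product of a 5'-acetyl group, so ring B is a 4,6-diacylresorcinol monomethyl ether and the ester is made in the last step by oxidation, not by a selective acylation.
Ring C is closed last, in one thermal operation, between free phloroglucinol (ring A: its C4a–H and the O1 hydroxyl) and the α-methoxy-β-keto ester 6, which carries ring B, C2, C3–OMe and C4; the bonds formed are C4–C4a and O1–C2.
Ring order: B (bought), A (bought), C (key step).
No ring A is built, no ring A hydroxyl is protected, one benzyl ether is the only protecting group, and no pyranone, sulfoxide or diene is needed.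

Key step: step 5

Remark: compounds 1, 4 and 7 are taken as commercial; the target is achiral, so no stereocentre has to be set.

**Route**

Step 1
Reactants: 1 1-(4-hydroxy-2-methoxyphenyl)ethanone
Product: 2 5-acetyl-2-hydroxy-4-methoxybenzaldehyde
Conditions: (CH2)6N4 (2 equiv), CF3CO2H, 90 °C; then H2O, 60 °C
Reagents that add atoms: hexamethylenetetramine, C1N2CN3CN1CN(C2)C3; water, O
Why: Duff ortho-formylation, in which the iminium ion from protonated hexamethylenetetramine is delivered ortho to the phenol; of the two ortho positions, C5 (para to OMe, unhindered) should react in preference to C3, which is flanked by OH and OMe, and hydrolysis of the benzylic iminium gives the salicylaldehyde.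

Step 2
Reactants: 2 5-acetyl-2-hydroxy-4-methoxybenzaldehyde
Product: 3 5-acetyl-2-(benzyloxy)-4-methoxybenzaldehyde
Conditions: BnBr (1.1 equiv), K2CO3 (1.5 equiv), DMF, rt
Reagents that add atoms: benzyl bromide, BrCc1ccccc1
Why: Williamson etherification of the chelated phenol; the benzyl ether later keeps this oxygen from lactonising onto the keto ester (4-hydroxycoumarin formation) and is the only protecting group of the route.

Step 3
Reactants: 3 5-acetyl-2-(benzyloxy)-4-methoxybenzaldehyde; 4 methyl methoxyacetate
Product: 5 methyl 3-[5-acetyl-2-(benzyloxy)-4-methoxyphenyl]-3-hydroxy-2-methoxypropanoate (racemic mixture of diastereomers)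
Conditions: 4 (1.3 equiv), LiN(i-Pr)2 (1.25 equiv), THF, −78 °C; then 3, −78 °C; AcOH quench at −78 °C
Reagents that add atoms: none
Why: Directed aldol addition of the lithium enolate of the glycolate ester to the aldehyde, which at −78 °C should be much faster than proton transfer from, or addition to, the aryl methyl ketone; the two new stereocentres form as a mixture of no consequence, since both are destroyed later (C3 in step 4, C2 in step 5).

Step 4
Reactants: 5 methyl 3-[5-acetyl-2-(benzyloxy)-4-methoxyphenyl]-3-hydroxy-2-methoxypropanoate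
Product: 6 methyl 3-[5-acetyl-2-(benzyloxy)-4-methoxyphenyl]-2-methoxy-3-oxopropanoate (racemic)
Conditions: Dess–Martin periodinane (1.3 equiv), CH2Cl2, 0 °C→rt
Reagents that add atoms: none
Why: Dess–Martin oxidation of the benzylic secondary alcohol to the β-keto ester under neutral conditions that should leave the acetyl group, the benzyl ether and the acidic CH(OMe) centre untouched.

Step 5
Reactants: 6 methyl 3-[5-acetyl-2-(benzyloxy)-4-methoxyphenyl]-2-methoxy-3-oxopropanoate; 7 phloroglucinol (benzene-1,3,5-triol)
Product: 10 2-[5-acetyl-2-(benzyloxy)-4-methoxyphenyl]-5,7-dihydroxy-3-methoxy-4H-chromen-4-one, via aroyl(methoxy)ketene 8 (not isolated), via 2-acylphloroglucinol diketone 9 (not isolated)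
Conditions: 7 (3 equiv, anhydrous), neat melt, 240 °C, N2, microwave or preheated bath, 5–10 min; H2O trituration
Reagents that add atoms: none
Why: Mentzer-type thermal chromone synthesis in its solvent-free form: at 240 °C the β-keto ester 6 should lose methanol to the aroyl(methoxy)ketene 8, which acylates the very nucleophilic ring carbon of phloroglucinol (directly, or by O-acylation and thermal acyl shift) to give the 2-acylphloroglucinol 9, so that the C4–C4a carbon–carbon bond is made onto an unfunctionalised arene C–H. An ortho hydroxyl of 9 then adds to the ring B ketone (6-exo-trig) and the hemiketal loses water, which closes ring C at O1–C2 and gives the chelated 5-hydroxychromone. The closest known reactions are the catalyst-free condensations of phloroglucinol with aroylacetates and with α-substituted β-keto esters, which give 5,7-dihydroxyflavones and 3-substituted chromones. No stereocentre is formed, and the threefold symmetry of phloroglucinol removes any question of regiochemistry on ring A. The step needs chromone and not coumarin formation, which the neutral medium, the α-methoxy substituent and the hindered, donor-deactivated aryl ketone should secure, and a single annulation, which the excess of phloroglucinol and the deactivation of the product by its chelated carbonyl should secure. The benzyl ether keeps the 2'-oxygen from lactonising onto the ketene, and the 5'-acetyl group is a spectator.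

Step 6
Reactants: 10 2-[5-acetyl-2-(benzyloxy)-4-methoxyphenyl]-5,7-dihydroxy-3-methoxy-4H-chromen-4-one
Product: 11 2-(5-acetyl-2-hydroxy-4-methoxyphenyl)-5,7-dihydroxy-3-methoxy-4H-chromen-4-one
Conditions: H2 (1 atm), Pd/C (10 wt% palladium on carbon), EtOAc–THF, rt
Reagents that add atoms: none
Why: Catalytic hydrogenolysis of the single aryl benzyl ether, which at 1 atm and room temperature should be much faster than reduction of the donor-deactivated aryl methyl ketone or of the chromone C2=C3 bond.

Step 7
Reactants: 11 2-(5-acetyl-2-hydroxy-4-methoxyphenyl)-5,7-dihydroxy-3-methoxy-4H-chromen-4-one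
Product: 12 5-(5,7-dihydroxy-3-methoxy-4-oxo-4H-chromen-2-yl)-4-hydroxy-2-methoxyphenyl acetate (5,7,2',5'-tetrahydroxy-3,4'-dimethoxyflavone 5'-acetate)
Conditions: mCPBA (1.5 equiv), CF3CO2H (0.2 equiv), EtOAc, 0 °C→rt; aq Na2S2O3
Reagents that add atoms: 3-chloroperoxybenzoic acid, O=C(OO)c1cccc(Cl)c1
Why: Baeyer–Villiger oxidation in which the aryl group, made electron-rich by its ortho methoxy and para hydroxy substituents, migrates far better than methyl, so the C-acetyl group becomes the O-acetate at C5' (as in the conversion of 4-hydroxyacetophenone into hydroquinone monoacetate); the acyl-deactivated ring A, the chelated carbonyl and the vinylogous-ester C2=C3 bond should not react at room temperature, and the new acetate has no neighbouring hydroxyl to migrate to.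

**Compound list**

1 | 1-(4-hydroxy-2-methoxyphenyl)ethanone | CC(=O)c1ccc(O)cc1OC | starting material
2 | 5-acetyl-2-hydroxy-4-methoxybenzaldehyde | CC(=O)c1cc(C=O)c(O)cc1OC | intermediate
3 | 5-acetyl-2-(benzyloxy)-4-methoxybenzaldehyde | CC(=O)c1cc(C=O)c(OCc2ccccc2)cc1OC | intermediate
4 | methyl methoxyacetate | COCC(=O)OC | starting material
5 | methyl 3-[5-acetyl-2-(benzyloxy)-4-methoxyphenyl]-3-hydroxy-2-methoxypropanoate (racemic mixture of diastereomers) | COC(C(O)c1cc(C(C)=O)c(OC)cc1OCc1ccccc1)C(=O)OC | intermediate
6 | methyl 3-[5-acetyl-2-(benzyloxy)-4-methoxyphenyl]-2-methoxy-3-oxopropanoate (racemic) | COC(C(=O)c1cc(C(C)=O)c(OC)cc1OCc1ccccc1)C(=O)OC | intermediate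
7 | phloroglucinol (benzene-1,3,5-triol) | Oc1cc(O)cc(O)c1 | starting material
8 | 2-[5-acetyl-2-(benzyloxy)-4-methoxybenzoyl]-2-methoxyethen-1-one (aroyl(methoxy)ketene, not isolated) | COC(=C=O)C(=O)c1cc(C(C)=O)c(OC)cc1OCc1ccccc1 | intermediate
9 | 1-[5-acetyl-2-(benzyloxy)-4-methoxyphenyl]-2-methoxy-3-(2,4,6-trihydroxyphenyl)propane-1,3-dione (racemic, not isolated) | COC(C(=O)c1cc(C(C)=O)c(OC)cc1OCc1ccccc1)C(=O)c1c(O)cc(O)cc1O | intermediate
10 | 2-[5-acetyl-2-(benzyloxy)-4-methoxyphenyl]-5,7-dihydroxy-3-methoxy-4H-chromen-4-one | COc1c(-c2cc(C(C)=O)c(OC)cc2OCc2ccccc2)oc2cc(O)cc(O)c2c1=O | intermediate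
11 | 2-(5-acetyl-2-hydroxy-4-methoxyphenyl)-5,7-dihydroxy-3-methoxy-4H-chromen-4-one | COc1c(-c2cc(C(C)=O)c(OC)cc2O)oc2cc(O)cc(O)c2c1=O | intermediate
12 | 5,7,2',5'-tetrahydroxy-3,4'-dimethoxyflavone 5'-acetate | COc1cc(O)c(-c2oc3cc(O)cc(O)c3c(=O)c2OC)cc1OC(C)=O | target

**Step count and risks**

Total step count: 7. Longest linear sequence: 7 (1 → 12; compounds 4 and 7 are bought).

Steps most likely to fail:

1. Step 5 (key annulation). The ketene may be captured on a phloroglucinol oxygen without the acyl shift to carbon, the phenol may attack the ketone in the Pechmann sense, or the benzyl group may migrate at 240 °C. The fallback would set out from aldehyde 3. Pinnick oxidation (NaClO2, NaH2PO4, 2-methyl-2-butene, t-BuOH–H2O) would give 5-acetyl-2-(benzyloxy)-4-methoxybenzoic acid F1, and (COCl)2 with catalytic DMF would give 5-acetyl-2-(benzyloxy)-4-methoxybenzoyl chloride F2. The polylithium salt of commercial 2-methoxy-1-(2,4,6-trihydroxyphenyl)ethanone F3 (LiN(SiMe3)2, 5 equiv, THF, −78 °C) would be C-acylated by F2 to give diketone 9, now isolated, and cyclodehydration (AcOH, catalytic H2SO4, 60 °C) would return to the route at 10.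

2. Step 7 (Baeyer–Villiger on the free triphenol). Peracid addition to the doubly donor-substituted ketone may be slow, and prolonged exposure may lead to electrophilic hydroxylation or quinone formation on the free phenol rings. The fallback would set out from 10 and move the oxidation to a stage with no free, reactive phenol. TBSCl and imidazole (DMF, rt) would silylate the 7-hydroxyl only, the 5-hydroxyl being chelated, to give 2-[5-acetyl-2-(benzyloxy)-4-methoxyphenyl]-7-[(tert-butyldimethylsilyl)oxy]-5-hydroxy-3-methoxy-4H-chromen-4-one F4. Baeyer–Villiger oxidation (mCPBA, CH2Cl2) would give 4-(benzyloxy)-5-{7-[(tert-butyldimethylsilyl)oxy]-5-hydroxy-3-methoxy-4-oxo-4H-chromen-2-yl}-2-methoxyphenyl acetate F5. Hydrogenolysis (H2, Pd/C, EtOAc) would give 5-{7-[(tert-butyldimethylsilyl)oxy]-5-hydroxy-3-methoxy-4-oxo-4H-chromen-2-yl}-4-hydroxy-2-methoxyphenyl acetate F6, and HF·pyridine (THF, 0 °C), which spares aryl acetates, would return to the route at 12.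

3. Step 1 (Duff formylation). Formylation may go in part to C3, between OH and OMe, or twice. The fallback would set out from 1 and fix the position by electrophilic bromination para to the methoxy group. NBS (MeCN, 0 °C) would give 1-(5-bromo-4-hydroxy-2-methoxyphenyl)ethanone F7, and BnBr with K2CO3 (DMF) would give 1-[4-(benzyloxy)-5-bromo-2-methoxyphenyl]ethanone F8. Reductive carbonylation (Pd(OAc)2, di(1-adamantyl)-n-butylphosphine, CO/H2 5 bar, TMEDA, toluene, 100 °C), which tolerates the ketone, would return to the route at 3.

**Further compounds**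

F1 | step 5 | 5-acetyl-2-(benzyloxy)-4-methoxybenzoic acid | CC(=O)c1cc(C(=O)O)c(OCc2ccccc2)cc1OC
F2 | step 5 | 5-acetyl-2-(benzyloxy)-4-methoxybenzoyl chloride | CC(=O)c1cc(C(=O)Cl)c(OCc2ccccc2)cc1OC
F3 | step 5 | 2-methoxy-1-(2,4,6-trihydroxyphenyl)ethanone | COCC(=O)c1c(O)cc(O)cc1O
F4 | step 7 | 2-[5-acetyl-2-(benzyloxy)-4-methoxyphenyl]-7-[(tert-butyldimethylsilyl)oxy]-5-hydroxy-3-methoxy-4H-chromen-4-one | COc1c(-c2cc(C(C)=O)c(OC)cc2OCc2ccccc2)oc2cc(O[Si](C)(C)C(C)(C)C)cc(O)c2c1=O
F5 | step 7 | 4-(benzyloxy)-5-{7-[(tert-butyldimethylsilyl)oxy]-5-hydroxy-3-methoxy-4-oxo-4H-chromen-2-yl}-2-methoxyphenyl acetate | COc1c(-c2cc(OC(C)=O)c(OC)cc2OCc2ccccc2)oc2cc(O[Si](C)(C)C(C)(C)C)cc(O)c2c1=O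
F6 | step 7 | 5-{7-[(tert-butyldimethylsilyl)oxy]-5-hydroxy-3-methoxy-4-oxo-4H-chromen-2-yl}-4-hydroxy-2-methoxyphenyl acetate | COc1c(-c2cc(OC(C)=O)c(OC)cc2O)oc2cc(O[Si](C)(C)C(C)(C)C)cc(O)c2c1=O
F7 | step 1 | 1-(5-bromo-4-hydroxy-2-methoxyphenyl)ethanone | CC(=O)c1cc(Br)c(O)cc1OC
F8 | step 1 | 1-[4-(benzyloxy)-5-bromo-2-methoxyphenyl]ethanone | CC(=O)c1cc(Br)c(OCc2ccccc2)cc1OC
A1 | direct plan | vanillin | COc1cc(C=O)ccc1O
A2 | direct plan | 2-(benzyloxy)-4-methoxy-5-(methoxymethoxy)benzoic acid | COCOc1cc(C(=O)O)c(OCc2ccccc2)cc1OC
A3 | direct plan | 4-(dimethylamino)-1-methoxy-3-(4-methylbenzenesulfinyl)but-3-en-2-one | COCC(=O)C(=CN(C)C)S(=O)c1ccc(C)cc1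
A4 | direct plan | 4-(benzyloxy)-2-methoxy-5-[3-methoxy-5-(4-methylbenzenesulfinyl)-4-oxo-4H-pyran-2-yl]phenyl acetate | COc1c(-c2cc(OC(C)=O)c(OC)cc2OCc2ccccc2)occ(S(=O)c2ccc(C)cc2)c1=O
A5 | direct plan | (1Z)-1-methoxy-1,3-bis(trimethylsilyloxy)buta-1,3-diene | CO/C(O[Si](C)(C)C)=C/C(=C)O[Si](C)(C)C
A6 | direct plan | 4-(benzyloxy)-5-(5,7-dihydroxy-3-methoxy-4-oxo-4H-chromen-2-yl)-2-methoxyphenyl acetate | COc1c(-c2cc(OC(C)=O)c(OC)cc2OCc2ccccc2)oc2cc(O)cc(O)c2c1=O
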